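**Retrosynthetic overview**

1. Target 33 ⇐ macrocycle 31 by acidolysis (two acetonides, tert-butyl ester) with closure of the γ-lactone (O7–C19) last; 31 ⇐ aldehyde 30 by Nozaki–Hiyama–Kishi closure of the ten-membered ring at C6–C7.
2. The C2–C6 arm is grown on aldehyde 14: syn-glycolate aldol (C2, C3), ynone and 1,3-syn reduction (C4), anti-carbomagnesiation/iodination (C5=C6, CH3-16); the cis-11,12-diol comes from osmylation of C11=C12.
3. Key disconnection: the six-membered ring of 14 ⇐ tiglic aldehyde 12 (C2, C1, CH3-15, C14, C13) + enal 11 (C12–C9 plus the C7/C8/C17/C19 unit) by vinylogous aldol condensation/6π-electrocyclization, which makes C12–C13 and C1–C10 in one flask.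
4. Enabling feature: ring C1–C14=C13–C12–C11–C10 has the quaternary methyl carbon C1 next to C10 and a methyl on C11, so it is a masked 1,5-dimethylcyclohexa-2,4-diene-1-carbaldehyde (two 2-methylbut-2-enal-type C5 units); its C11=C12 bond is the latent cis-diol and its formyl carbon is C2.
5. Enal 11 ⇐ D-tartrate acetonide 1 (C7, C8, C17, C19; CH3-18 by α-methylation; C9–C12 and CH3-20 by aldol with prenal, then SeO2). Ring order: dioxolane (temporary) → six-membered ring → ten-membered ring → γ-lactone.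

Key step: step 7

Numbering used in the text (briarane skeleton): C1 quaternary carbon with CH3-15; C2, C3, C4, C9 acetoxy carbons; C5(CH3-16)=C6; C7 lactone O-carbon; C8 and C17 (CH3-18) tertiary carbinols; C19 lactone carbonyl; C10; C11 (CH3-20); C12; C13=C14.

Assumption on the chemistry: α-substitution of tartrate acetonide enolates is taken to run with overall retention (the two carbonyl groups stay trans), as known for the diester; if the first methylation ran with inversion, the L-tartrate series would be used. Compounds 1, 7, 12, 15 and 16 are taken as commercial.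

**Route**

Step 1
Reactants: 1 dimethyl (4S,5S)-2,2-dimethyl-1,3-dioxolane-4,5-dicarboxylate (dimethyl 2,3-O-isopropylidene-D-tartrate)
Product: 2 (4S,5S)-5-(methoxycarbonyl)-2,2-dimethyl-1,3-dioxolane-4-carboxylic acid
Conditions: KOH (1.0 equiv), MeOH, 0 °C to rt; then aq. HCl to pH 2
Reagents that add atoms: potassium hydroxide, [K+].[OH-]
Why: Mono-saponification of a C2-symmetric diester (ester hydrolysis), in which the first carboxylate slows the second hydrolysis; no stereocenter is touched.

Step 2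
Reactants: 2 (4S,5S)-5-(methoxycarbonyl)-2,2-dimethyl-1,3-dioxolane-4-carboxylic acid
Product: 3 4-tert-butyl 5-methyl (4S,5S)-2,2-dimethyl-1,3-dioxolane-4,5-dicarboxylate
Conditions: Cl3CC(=NH)OtBu (2 equiv), CH2Cl2/cyclohexane, rt
Reagents that add atoms: tert-butyl 2,2,2-trichloroacetimidate, CC(C)(C)OC(=N)C(Cl)(Cl)Cl
Why: O-alkylation of the carboxylic acid by the trichloroacetimidate (tert-butyl ester formation, self-catalysed by the acid) leaves the methyl ester and the acetonide intact.

Step 3
Reactants: 3 4-tert-butyl 5-methyl (4S,5S)-2,2-dimethyl-1,3-dioxolane-4,5-dicarboxylate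
Product: 4 tert-butyl (4S,5S)-5-(dimethylcarbamoyl)-2,2-dimethyl-1,3-dioxolane-4-carboxylate
Conditions: Me2NH (2 M in THF, 5 equiv), MeOH, rt
Reagents that add atoms: dimethylamine, CNC
Why: Chemoselective ester aminolysis: the α-alkoxy methyl ester reacts with the amine at room temperature while the tert-butyl ester is inert, and the trans-dioxolane is also the thermodynamic isomer.

Step 4
Reactants: 4 tert-butyl (4S,5S)-5-(dimethylcarbamoyl)-2,2-dimethyl-1,3-dioxolane-4-carboxylate
Product: 6 tert-butyl (4S,5S)-5-(dimethylcarbamoyl)-2,2,4-trimethyl-1,3-dioxolane-4-carboxylate, via lithium ester enolate 5 (not isolated)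
Conditions: LiN(iPr)2 (1.1 equiv), THF/DMPU, -78 °C; then MeI, -78 to -40 °C
Reagents that add atoms: iodomethane, CI
Why: α-Alkylation of the tartrate acetonide ester enolate: the amide base removes the more acidic ester α-hydrogen (not the amide α-hydrogen), β-elimination is slow because the ring C–O bond lies in the enolate plane, and iodomethane enters with retention (carbonyl groups stay trans), which sets C17.

Step 5
Reactants: 6 tert-butyl (4S,5S)-5-(dimethylcarbamoyl)-2,2,4-trimethyl-1,3-dioxolane-4-carboxylate; 7 3-methylbut-2-enal (prenal)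
Product: 10 tert-butyl (4S,5S)-5-[(1R)-1-[(tert-butyldimethylsilyl)oxy]-3-methylbut-2-en-1-yl]-5-(dimethylcarbamoyl)-2,2,4-trimethyl-1,3-dioxolane-4-carboxylate, via lithium amide enolate 8 (not isolated), via lithium aldolate 9 (not isolated)
Conditions: LiN(iPr)2 (1.1 equiv), THF, -78 °C; 7, -78 °C; then TBSOTf, 2,6-lutidine, -78 to 0 °C
Reagents that add atoms: tert-butyldimethylsilyl trifluoromethanesulfonate, CC(C)(C)[Si](C)(C)OS(=O)(=O)C(F)(F)F
Why: Aldol 1,2-addition of the tetrasubstituted lithium amide enolate through a closed Zimmerman–Traxler transition state: lithium bridged to the cis ester carbonyl delivers the aldehyde to the enolate face anti to CH3-18 (sets C8, carbonyl groups stay trans), the enolate geometry with the ring oxygen cis to NMe2 places O9 anti to O8 (sets C9), and silylation in the same flask blocks retro-aldol.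

Step 6
Reactants: 10 silyl ether (as above)
Product: 11 tert-butyl (4S,5S)-5-[(1R,2E)-1-[(tert-butyldimethylsilyl)oxy]-3-methyl-4-oxobut-2-en-1-yl]-5-(dimethylcarbamoyl)-2,2,4-trimethyl-1,3-dioxolane-4-carboxylate
Conditions: SeO2 (1.2 equiv), 1,4-dioxane, 80 °C
Reagents that add atoms: selenium dioxide, O=[Se]=O
Why: Allylic oxidation with SeO2 (ene reaction then [2,3]-shift) attacks the E-methyl group at the more substituted alkene terminus and gives the (E)-enal with the formyl carbon (C12) trans to C9; no stereocenter is involved.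

Step 7
Reactants: 11 (E)-enal (as above); 12 (E)-2-methylbut-2-enal (tiglic aldehyde)
Product: 14 tert-butyl (4S,5S)-5-[(R)-[(tert-butyldimethylsilyl)oxy][(1S,6S)-6-formyl-2,6-dimethylcyclohexa-2,4-dien-1-yl]methyl]-5-(dimethylcarbamoyl)-2,2,4-trimethyl-1,3-dioxolane-4-carboxylate, via (2Z,4Z,6E)-trienal 13 (not isolated)
Conditions: pyrrolidine (0.3 equiv), PhCO2H (0.3 equiv), 12 (4 equiv, slow addition), 4 Å MS, toluene, 40 °C, then 80 °C
Reagents that add atoms: none
Why: Pyrrolidine turns 12 into its dienamine, whose γ-carbon (C13) adds to the formyl carbon (C12) of 11 and, after loss of water, gives trienal 13; reversible iminium, dienamine and 2H-pyran equilibria interconvert its double-bond isomers until the (2Z,4Z,6E) isomer closes by thermal disrotatory 6π-electrocyclization, which forms C1–C10. The closest known reaction type is the amine-catalysed formal [3+3] union of two enals to a cyclohexadiene carbaldehyde, that is a vinylogous aldol condensation followed by hexatriene-to-cyclohexadiene closure. The six-membered carbocycle is the only ring closed, and it closes in the pericyclic 6π disrotatory mode. Disrotation with the formyl group and H10 inside and CH3-15 and C9 outside puts CH3-15 and C9 cis (relative configuration of C1 and C10), and the absolute sense comes from C9: the bond forms at the electrophilic terminus C10 anti to the C9–O bond in the conformer where C9–H eclipses C10=C11 to avoid allylic strain with CH3-20. The step needs cross- over self-condensation, γ- over α-attack and the formyl-inside closure: 11 is the more electrophilic aldehyde and has only one hindered γ-hydrogen, α-adducts revert, the flat formyl group tolerates the inside position better than methyl, and the quaternary C1 of 14 stops the diene from moving into conjugation.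

Step 8
Reactants: 15 (S)-4-benzyloxazolidin-2-one; 16 [(tert-butyldimethylsilyl)oxy]acetic acid
Product: 18 (S)-4-benzyl-3-{[(tert-butyldimethylsilyl)oxy]acetyl}oxazolidin-2-one, via mixed pivalic anhydride 17 (not isolated)
Conditions: t-BuCOCl, Et3N, THF, -20 °C; then 15, LiCl, rt
Reagents that add atoms: none
Why: N-Acylation of the oxazolidinone by the mixed anhydride (acyl transfer at the less hindered carbonyl, LiCl/Et3N activation); no new stereocenter.

Step 9
Reactants: 14 cyclohexadiene carbaldehyde (as above); 18 glycolate imide (as above)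
Product: 20 syn-aldol imide: (4S)-4-benzyl-3-[(2S,3R)-2-[(tert-butyldimethylsilyl)oxy]-3-hydroxy-3-(cyclohexadienyl)propanoyl]oxazolidin-2-one, the cyclohexadienyl group being C1 of 14 (new C2 carbinol and C3 silyl ether as in the target), via dibutylboron enolate 19 (not isolated)
Conditions: Bu2BOTf, Et3N, CH2Cl2, -78 to 0 °C; 14, -78 to 0 °C; then pH 7 buffer, MeOH, H2O2
Reagents that add atoms: none
Why: Evans syn-aldol: the (Z)-boron enolate adds through a chair transition state in which the auxiliary fixes the enolate face, giving the 2,3-syn glycolate adduct and overriding the weak bias of the α-quaternary aldehyde; this sets C2 and C3.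

Step 10
Reactants: 20 syn-aldol imide
Product: 21 imide triol: 20 with a cis-diol at C11 and C12, both hydroxyls on the ring face opposite the C10 side chain
Conditions: OsO4 (5 mol %), N-methylmorpholine N-oxide, acetone/H2O, 0 °C to rt
Reagents that add atoms: N-methylmorpholine N-oxide, C[N+]1([O-])CCOCC1; water, O; osmium tetroxide (catalyst), O=[Os](=O)(=O)=O
Why: Upjohn dihydroxylation: OsO4 takes the more electron-rich trisubstituted C11=C12 bond of the diene from the face opposite the C10 side chain (which screens C11 and C12 in either half-chair), giving the cis-11,12-diol and setting C11 and C12.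

Step 11
Reactants: 21 imide triol
Product: 22 acetonide: 21 with O11 and O12 joined as an isopropylidene acetal, C2 hydroxyl free
Conditions: 2-methoxypropene, PPTS (cat.), CH2Cl2, 0 °C; MeOH quench
Reagents that add atoms: 2-methoxypropene, COC(C)=C
Why: Acid-catalysed acetonide formation is favoured for the cis-1,2-diol (five-membered dioxolane); any mixed ketal at the hindered C2 hydroxyl is cleaved in the methanol quench.

Step 12
Reactants: 22 acetonide
Product: 23 Weinreb amide: 22 with the oxazolidinone replaced by N(OMe)Me at C4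
Conditions: MeONHMe·HCl, Me3Al, CH2Cl2, 0 °C to rt
Reagents that add atoms: N,O-dimethylhydroxylamine hydrochloride, CNOC.Cl
Why: Aluminium amide transamination of the β-hydroxy imide (Weinreb amide formation) releases the auxiliary, while the hindered tert-butyl ester and the dimethylamide do not react.

Step 13
Reactants: 23 Weinreb amide
Product: 24 ynone: C4 ketone carrying the ethynyl group (C5≡C6H), C2 hydroxyl free
Conditions: HC≡CMgBr (4 equiv), THF, -20 to 0 °C; aq. NH4Cl
Reagents that add atoms: ethynylmagnesium bromide, C#C[Mg]Br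
Why: Grignard addition to the Weinreb amide stops at the chelated tetrahedral intermediate and gives the ketone on work-up; the tert-butyl ester and the hindered tertiary amide are spared.

Step 14
Reactants: 24 ynone
Product: 25 propargylic diol: C4 carbinol 1,3-syn to the C2 hydroxyl
Conditions: Et2BOMe, THF/MeOH (4:1), -78 °C; NaBH4; AcOH, then MeOH co-evaporation
Reagents that add atoms: none
Why: Narasaka–Prasad reduction: the boron chelate between the C2 hydroxyl and the C4 ketone is reduced by external hydride in the axial sense, giving the 1,3-syn diol and setting C4.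

Step 15
Reactants: 25 propargylic diol
Product: 27 (Z)-iodoalkene diol: C4(OH)–C5(CH3)=C6H–I with iodine cis to C4, via alkenylmagnesium bromide 26 (not isolated)
Conditions: MeMgBr (5 equiv), CuI (0.2 equiv), Et2O/THF, -20 °C to rt; then I2, -78 to 0 °C
Reagents that add atoms: methylmagnesium bromide, C[Mg]Br; iodine, II
Why: Copper-catalysed anti-carbomagnesiation of the propargylic magnesium alkoxide puts methyl on C5 and magnesium on C6 in a five-membered chelate, and iodinolysis with retention gives the (Z)-iodoalkene; no stereocenter changes.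

Step 16
Reactants: 27 (Z)-iodoalkene diol
Product: 28 tetraol: free hydroxyls at C2, C3, C4 and C9
Conditions: HF·pyridine, pyridine, THF, 0 to 40 °C
Reagents that add atoms: none
Why: Fluoride-driven desilylation removes both silyl ethers, while buffered HF·pyridine leaves the acetonides, the tert-butyl ester and the alkenyl iodide alone.

Step 17
Reactants: 28 tetraol
Product: 29 tetraacetate: acetates at O2, O3, O4 and O9
Conditions: Ac2O, pyridine, DMAP (cat.), CH2Cl2, rt to 40 °C
Reagents that add atoms: acetic anhydride, CC(=O)OC(C)=O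
Why: DMAP-catalysed acylation acetylates the four secondary hydroxyls; all tertiary oxygens and O12 are still inside acetonides.

Step 18
Reactants: 29 tetraacetate
Product: 30 aldehyde: the C7 dimethylamide converted into the C7 formyl group
Conditions: Cp2Zr(H)Cl (2 equiv), THF, rt, 20 min
Reagents that add atoms: none
Why: Hydrozirconation of the tertiary amide carbonyl gives a zirconated hemiaminal that collapses to the aldehyde on work-up; acetates and the tert-butyl ester react much more slowly.

Step 19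
Reactants: 30 aldehyde
Product: 31 macrocyclic allylic alcohol: ten-membered ring closed at C6–C7, (5Z) alkene, free C7 hydroxyl configured as in the target
Conditions: CrCl2 (10 equiv), NiCl2 (0.1 equiv), DMSO/THF, rt, 0.002 M
Reagents that add atoms: none
Why: Nozaki–Hiyama–Kishi reaction: zerovalent nickel inserts into the alkenyl iodide with retention of the (Z) geometry, transmetallation gives the alkenylchromium species (trivalent chromium), and its intramolecular addition to the C7 aldehyde closes the ten-membered ring; the C7 carbinol is expected from Felkin–Anh attack anti to the C8–O bond, and the acetonide holds C19 away from O7 so no lactone forms yet.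

Step 20
Reactants: 31 macrocyclic allylic alcohol
Product: 33 target CNP0203328.1, via hydroxy acid 32 (not isolated)
Conditions: CF3CO2H/H2O (9:1), 0 °C to rt
Reagents that add atoms: none
Why: Acidolysis removes both acetonides and the tert-butyl ester, and the freed C19 acid lactonizes (acyl substitution, five-membered ring) onto O7, the only free γ-hydroxyl since O9 is acetylated, with retention at C7; the hydroxyls at C8, C11, C12 and C17 stay free.

**Compound list**

1 | dimethyl (4S,5S)-2,2-dimethyl-1,3-dioxolane-4,5-dicarboxylate | COC(=O)[C@H]1OC(C)(C)O[C@@H]1C(=O)OC | starting material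
2 | (4S,5S)-5-(methoxycarbonyl)-2,2-dimethyl-1,3-dioxolane-4-carboxylic acid | OC(=O)[C@H]1OC(C)(C)O[C@@H]1C(=O)OC | intermediate
3 | 4-tert-butyl 5-methyl (4S,5S)-2,2-dimethyl-1,3-dioxolane-4,5-dicarboxylate | CC(C)(C)OC(=O)[C@H]1OC(C)(C)O[C@@H]1C(=O)OC | intermediate
4 | tert-butyl (4S,5S)-5-(dimethylcarbamoyl)-2,2-dimethyl-1,3-dioxolane-4-carboxylate | CC(C)(C)OC(=O)[C@H]1OC(C)(C)O[C@@H]1C(=O)N(C)C | intermediate
5 | lithium ester enolate of 4 | [Li+].CC(C)(C)OC([O-])=C1OC(C)(C)O[C@@H]1C(=O)N(C)C | intermediate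
6 | tert-butyl (4S,5S)-5-(dimethylcarbamoyl)-2,2,4-trimethyl-1,3-dioxolane-4-carboxylate | CC(C)(C)OC(=O)[C@@]1(C)OC(C)(C)O[C@@H]1C(=O)N(C)C | intermediate
7 | 3-methylbut-2-enal | CC(C)=CC=O | starting material
8 | lithium amide enolate of 6 | [Li+].CN(C)C([O-])=C1OC(C)(C)O[C@]1(C)C(=O)OC(C)(C)C | intermediate
9 | lithium aldolate (C9 alkoxide) | [Li+].CC(C)=C[C@@H]([O-])[C@]1(C(=O)N(C)C)OC(C)(C)O[C@]1(C)C(=O)OC(C)(C)C | intermediate
10 | tert-butyl (4S,5S)-5-[(1R)-1-[(tert-butyldimethylsilyl)oxy]-3-methylbut-2-en-1-yl]-5-(dimethylcarbamoyl)-2,2,4-trimethyl-1,3-dioxolane-4-carboxylate | CC(C)=C[C@@H](O[Si](C)(C)C(C)(C)C)[C@]1(C(=O)N(C)C)OC(C)(C)O[C@]1(C)C(=O)OC(C)(C)C | intermediate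
11 | tert-butyl (4S,5S)-5-[(1R,2E)-1-[(tert-butyldimethylsilyl)oxy]-3-methyl-4-oxobut-2-en-1-yl]-5-(dimethylcarbamoyl)-2,2,4-trimethyl-1,3-dioxolane-4-carboxylate | O=C/C(C)=C/[C@@H](O[Si](C)(C)C(C)(C)C)[C@]1(C(=O)N(C)C)OC(C)(C)O[C@]1(C)C(=O)OC(C)(C)C | intermediate
12 | (E)-2-methylbut-2-enal | C/C=C(C)/C=O | starting material
13 | (2Z,4Z,6E)-2,6-dimethylocta-2,4,6-trienal carrying the C9 silyloxy carbon and the dioxolane unit at C8 of the chain | O=C/C(C)=C\C=C/C(C)=C/[C@@H](O[Si](C)(C)C(C)(C)C)[C@]1(C(=O)N(C)C)OC(C)(C)O[C@]1(C)C(=O)OC(C)(C)C | intermediate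
14 | tert-butyl (4S,5S)-5-[(R)-[(tert-butyldimethylsilyl)oxy][(1S,6S)-6-formyl-2,6-dimethylcyclohexa-2,4-dien-1-yl]methyl]-5-(dimethylcarbamoyl)-2,2,4-trimethyl-1,3-dioxolane-4-carboxylate | O=C[C@@]1(C)C=CC=C(C)[C@@H]1[C@@H](O[Si](C)(C)C(C)(C)C)[C@]2(C(=O)N(C)C)OC(C)(C)O[C@]2(C)C(=O)OC(C)(C)C | intermediate
15 | (S)-4-benzyloxazolidin-2-one | O=C1N[C@@H](Cc2ccccc2)CO1 | starting material
16 | [(tert-butyldimethylsilyl)oxy]acetic acid | CC(C)(C)[Si](C)(C)OCC(O)=O | starting material
17 | [(tert-butyldimethylsilyl)oxy]acetic pivalic anhydride | CC(C)(C)[Si](C)(C)OCC(=O)OC(=O)C(C)(C)C | intermediate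
18 | (S)-4-benzyl-3-{[(tert-butyldimethylsilyl)oxy]acetyl}oxazolidin-2-one | CC(C)(C)[Si](C)(C)OCC(=O)N1[C@@H](Cc2ccccc2)COC1=O | intermediate
19 | (Z)-dibutylboron enolate of 18 | CCCCB(CCCC)O/C(=C\O[Si](C)(C)C(C)(C)C)N1[C@@H](Cc2ccccc2)COC1=O | intermediate
20 | syn-aldol imide (C2 hydroxyl, C3 silyl ether, C4 acyl oxazolidinone) | O=C1OC[C@H](Cc2ccccc2)N1C(=O)[C@@H](O[Si](C)(C)C(C)(C)C)[C@H](O)[C@@]3(C)C=CC=C(C)[C@@H]3[C@@H](O[Si](C)(C)C(C)(C)C)[C@]4(C(=O)N(C)C)OC(C)(C)O[C@]4(C)C(=O)OC(C)(C)C | intermediate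
21 | imide triol (cis-11,12-diol) | O=C1OC[C@H](Cc2ccccc2)N1C(=O)[C@@H](O[Si](C)(C)C(C)(C)C)[C@H](O)[C@@]3(C)C=C[C@@H](O)[C@@](C)(O)[C@@H]3[C@@H](O[Si](C)(C)C(C)(C)C)[C@]4(C(=O)N(C)C)OC(C)(C)O[C@]4(C)C(=O)OC(C)(C)C | intermediate
22 | imide 11,12-acetonide | O=C1OC[C@H](Cc2ccccc2)N1C(=O)[C@@H](O[Si](C)(C)C(C)(C)C)[C@H](O)[C@@]3(C)C=C[C@H]5OC(C)(C)O[C@@]5(C)[C@@H]3[C@@H](O[Si](C)(C)C(C)(C)C)[C@]4(C(=O)N(C)C)OC(C)(C)O[C@]4(C)C(=O)OC(C)(C)C | intermediate
23 | C4 Weinreb amide | CON(C)C(=O)[C@@H](O[Si](C)(C)C(C)(C)C)[C@H](O)[C@@]1(C)C=C[C@H]2OC(C)(C)O[C@@]2(C)[C@@H]1[C@@H](O[Si](C)(C)C(C)(C)C)[C@]3(C(=O)N(C)C)OC(C)(C)O[C@]3(C)C(=O)OC(C)(C)C | intermediate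
24 | C4 ethynyl ketone (ynone) | C#CC(=O)[C@@H](O[Si](C)(C)C(C)(C)C)[C@H](O)[C@@]1(C)C=C[C@H]2OC(C)(C)O[C@@]2(C)[C@@H]1[C@@H](O[Si](C)(C)C(C)(C)C)[C@]3(C(=O)N(C)C)OC(C)(C)O[C@]3(C)C(=O)OC(C)(C)C | intermediate
25 | propargylic 2,4-syn diol | C#C[C@H](O)[C@@H](O[Si](C)(C)C(C)(C)C)[C@H](O)[C@@]1(C)C=C[C@H]2OC(C)(C)O[C@@]2(C)[C@@H]1[C@@H](O[Si](C)(C)C(C)(C)C)[C@]3(C(=O)N(C)C)OC(C)(C)O[C@]3(C)C(=O)OC(C)(C)C | intermediate
26 | (Z)-alkenylmagnesium bromide (bis-magnesium alkoxide) | Br[Mg]/C=C(C)\[C@H](O[Mg]Br)[C@@H](O[Si](C)(C)C(C)(C)C)[C@H](O[Mg]Br)[C@@]1(C)C=C[C@H]2OC(C)(C)O[C@@]2(C)[C@@H]1[C@@H](O[Si](C)(C)C(C)(C)C)[C@]3(C(=O)N(C)C)OC(C)(C)O[C@]3(C)C(=O)OC(C)(C)C | intermediate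
27 | (Z)-iodoalkene diol | I/C=C(C)\[C@H](O)[C@@H](O[Si](C)(C)C(C)(C)C)[C@H](O)[C@@]1(C)C=C[C@H]2OC(C)(C)O[C@@]2(C)[C@@H]1[C@@H](O[Si](C)(C)C(C)(C)C)[C@]3(C(=O)N(C)C)OC(C)(C)O[C@]3(C)C(=O)OC(C)(C)C | intermediate
28 | (Z)-iodoalkene tetraol (O2, O3, O4, O9 free) | I/C=C(C)\[C@H](O)[C@@H](O)[C@H](O)[C@@]1(C)C=C[C@H]2OC(C)(C)O[C@@]2(C)[C@@H]1[C@@H](O)[C@]3(C(=O)N(C)C)OC(C)(C)O[C@]3(C)C(=O)OC(C)(C)C | intermediate
29 | tetraacetate amide | I/C=C(C)\[C@H](OC(C)=O)[C@@H](OC(C)=O)[C@H](OC(C)=O)[C@@]1(C)C=C[C@H]2OC(C)(C)O[C@@]2(C)[C@@H]1[C@@H](OC(C)=O)[C@]3(C(=O)N(C)C)OC(C)(C)O[C@]3(C)C(=O)OC(C)(C)C | intermediate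
30 | tetraacetate C7 aldehyde | I/C=C(C)\[C@H](OC(C)=O)[C@@H](OC(C)=O)[C@H](OC(C)=O)[C@@]1(C)C=C[C@H]2OC(C)(C)O[C@@]2(C)[C@@H]1[C@@H](OC(C)=O)[C@]3(C=O)OC(C)(C)O[C@]3(C)C(=O)OC(C)(C)C | intermediate
31 | macrocyclic C7 allylic alcohol (bis-acetonide, tert-butyl ester, tetraacetate) | CC(=O)O[C@@H]1[C@@H](OC(C)=O)/C(C)=C\[C@H](O)[C@]2(OC(C)(C)O[C@]2(C)C(=O)OC(C)(C)C)[C@H](OC(C)=O)[C@H]3[C@]4(C)OC(C)(C)O[C@@H]4C=C[C@]3(C)[C@H]1OC(C)=O | intermediate
32 | seco hydroxy acid (C19 acid; O7, O8, O11, O12, O17 free) | CC(=O)O[C@@H]1[C@@H](OC(C)=O)/C(C)=C\[C@H](O)[C@@](O)([C@](C)(O)C(O)=O)[C@H](OC(C)=O)[C@H]2[C@](C)(O)[C@H](O)C=C[C@]2(C)[C@H]1OC(C)=O | intermediate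
33 | CNP0203328.1 | CC(=O)O[C@@H]1[C@@H](OC(C)=O)/C(C)=C\[C@@H]2OC(=O)[C@@](C)(O)[C@@]2(O)[C@H](OC(C)=O)[C@H]2[C@](C)(O)[C@H](O)C=C[C@]2(C)[C@H]1OC(C)=O | target

**Step count and risks**

Total step count: 20. Longest linear sequence: 19 steps (steps 1–7 and 9–20; step 8 is a one-step branch).

Steps most likely to fail:

1. Step 7. Possible failures: self-condensation of 12 outrunning the cross-condensation; incomplete equilibration of the double-bond isomers of 13; epimerisation at C9 by γ-deprotonation of the iminium of 11; weak facial control by C9 in the ring closure; [1,5]-migration of the formyl group of 14 at the closure temperature. The fallback sets out from 11 and comes back at 14. Wittig reaction of 11 with (triphenylphosphoranylidene)acetaldehyde should give the (2E,4E)-dienal F1. A second Wittig reaction with 2-(triphenylphosphoranylidene)propanal should give the all-E trienal F2, a double-bond isomer of 13. Iodine-catalysed photoequilibration of the polyene (catalytic I2, visible light, benzene, rt to 60 °C) should then feed the (2Z,4Z) isomer into the same disrotatory closure to 14, without amine and at lower temperature.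

2. Step 19. Possible failures: oligomerisation instead of ring closure; poor facial selectivity of the addition at C7; acetyl transfer from O9 to the new C7 alkoxide. The fallback sets out from 30 and comes back at 31. The ring is closed as before, but C7 is set afterwards: the mixture of 31 and its C7 epimer F3 is oxidised with Dess–Martin periodinane to the macrocyclic enone F4. F4 is reduced under reagent control (Corey–Bakshi–Shibata reduction with the (R)-Me-oxazaborolidine and BH3·SMe2, C8 acting as the large group) to 31.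

3. Step 5. Possible failures: retro-aldol on warming; β-elimination of the dioxolane enolate; low simple selectivity at C9. The fallback sets out from 6 and comes back at 10. Enolate 8 is C-acylated with 3-methylbut-2-enoyl chloride to the β-keto amide F5, which cannot revert and has C8 set as before. The C9 ketone is reduced under reagent control (Corey–Bakshi–Shibata reduction with the (S)-Me-oxazaborolidine and BH3·SMe2) to the allylic alcohol F6, and silylation (TBSOTf, 2,6-lutidine) gives 10.

Further compounds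

F1 | step 7 | (2E,4E)-dienal from 11 (C14 formyl, C12=C13 in place) | O=C/C=C/C(C)=C/[C@@H](O[Si](C)(C)C(C)(C)C)[C@]1(C(=O)N(C)C)OC(C)(C)O[C@]1(C)C(=O)OC(C)(C)C
F2 | step 7 | all-E trienal, (2E,4E) isomer of 13 | O=C/C(C)=C/C=C/C(C)=C/[C@@H](O[Si](C)(C)C(C)(C)C)[C@]1(C(=O)N(C)C)OC(C)(C)O[C@]1(C)C(=O)OC(C)(C)C
F3 | step 19 | C7 epimer of 31 | CC(=O)O[C@@H]1[C@@H](OC(C)=O)/C(C)=C\[C@@H](O)[C@]2(OC(C)(C)O[C@]2(C)C(=O)OC(C)(C)C)[C@H](OC(C)=O)[C@H]3[C@]4(C)OC(C)(C)O[C@@H]4C=C[C@]3(C)[C@H]1OC(C)=O
F4 | step 19 | macrocyclic C7 enone | CC(=O)O[C@@H]1[C@@H](OC(C)=O)/C(C)=C\C(=O)[C@]2(OC(C)(C)O[C@]2(C)C(=O)OC(C)(C)C)[C@H](OC(C)=O)[C@H]3[C@]4(C)OC(C)(C)O[C@@H]4C=C[C@]3(C)[C@H]1OC(C)=O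
F5 | step 5 | C9 β-keto amide | CC(C)=CC(=O)[C@]1(C(=O)N(C)C)OC(C)(C)O[C@]1(C)C(=O)OC(C)(C)C
F6 | step 5 | C9 allylic alcohol (9R) | CC(C)=C[C@@H](O)[C@]1(C(=O)N(C)C)OC(C)(C)O[C@]1(C)C(=O)OC(C)(C)C
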